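**Plan**

- Cuts: the dihydropyran at its O–C(spiro) bond and its CH2–CH2 bond (hetero-Diels–Alder), giving alantolactone and an elemane-type 2-substituted acrolein; the enal side chain back through enol triflate, acetyl and nitrile to a ring ketone; the isopropenyl–ring bond (conjugate addition); the carbocycle at the bond between its CH2 and the isopropenyl-bearing CH (aldol C=C) and at the quaternary carbon–CH2 bond (Michael), down to tiglic aldehyde and methyl vinyl ketone.
- Forward order: the cyclohexane ring first (one-pot Michael/aldol annulation), then isopropenyl, then the three-carbon enal side chain, and last the spiro-dihydropyran by union with alantolactone.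
- Enabling feature: in the elemane cyclohexane, the CH2 between the isopropenyl-bearing CH and the side-chain-bearing CH is the α-carbon of a latent cyclohex-2-enone (side-chain carbon = C=O, isopropenyl carbon = β-carbon). The adjacent quaternary carbon (CH3, CH=CH2) is the α-carbon of tiglic aldehyde, whose dienamine unveils the vinyl group by deconjugation.
- Stereochemistry: quaternary carbon from the amine catalyst; isopropenyl carbon by axial cuprate attack anti to the vinyl group; side-chain carbon by equilibration to the equatorial acetyl; spiro carbon by cycloaddition on the convex face of the cis-fused lactone; the four eudesmane centres are bought with alantolactone.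

Key step: step 1

Remark (assumption): alantolactone is used as the commercial natural product, (3aR,5S,8aR,9aR), which matches the eudesmane half of the target. The elemane half belongs to the series enantiomeric to (−)-β-elemene and is therefore built by synthesis.

**Route**

Step 1
Reactants: 1 (E)-2-methylbut-2-enal (tiglic aldehyde); 2 but-3-en-2-one (methyl vinyl ketone)
Product: 5 (R)-4-ethenyl-4-methylcyclohex-2-en-1-one, via keto-aldehyde 3 (not isolated), via ketol 4 (not isolated)
Conditions: (S)-N-(4-dodecylphenylsulfonyl)pyrrolidine-2-carboxamide (20 mol %), ClCH2CH2Cl, 0 °C to rt, 2 added slowly; then pyrrolidine (30 mol %), AcOH (30 mol %), 40 °C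
Reagents that add atoms: none
Why: Proposed new method: the prolinamide condenses with 1 to the conjugated (1E)-dienamine, whose α-carbon adds to 2 held by the sulfonamide N–H, and hydrolysis gives keto-aldehyde 3; the methyl ketone of 3 then adds as its enamine to the neopentyl aldehyde (ketol 4) and loss of water gives 5. The closest known reaction type is the amine-catalysed enantioselective Michael/aldol (Robinson) annulation of α,α-disubstituted aldehydes with vinyl ketones, together with the racemic pyrrolidine-enamine annulation of α-branched aldehydes with 2. The carbocycle closes in a 6-(enolendo)-exo-trig aldol mode between the ketone methyl carbon and the aldehyde carbon, which become the α- and β-carbons of the enone. The single stereocentre, the quaternary carbon carrying methyl and the vinyl group unveiled by deconjugation of 1, is set in the Michael event by the catalyst: attack on the face of the (1E)-dienamine syn to the directing N–H of the (S)-catalyst leads to (R) in the working model, and the mirror-image catalyst would be used if the opposite sense were found. The step needs α- rather than γ-alkylation (or [4+2] addition) of the dienamine and a single dienamine geometry; the α-carbon bears the largest HOMO coefficient of a 1-aminodiene, hydrogen-bonded delivery places the β-carbon of 2 over it, and the extended s-trans (1E) form keeps the vinyl group trans to nitrogen. The aldol/dehydration stage cannot erode the result because the quaternary carbon has no α-hydrogen.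

Step 2
Reactants: 5 (R)-4-ethenyl-4-methylcyclohex-2-en-1-one
Product: 7 (3R,4R)-4-ethenyl-4-methyl-3-(prop-1-en-2-yl)cyclohexan-1-one, via bromomagnesium enolate 6 (not isolated)
Conditions: CH2=C(CH3)MgBr (1.5 equiv), CuBr·SMe2 (10 mol %), THF, −78 to −30 °C; sat. aq. NH4Cl
Reagents that add atoms: isopropenylmagnesium bromide, C=C(C)[Mg]Br
Why: Copper-catalysed conjugate addition of an alkenyl Grignard reagent; the flat vinyl group should take the pseudoaxial site at the quaternary carbon, so stereoelectronically preferred axial attack at the β-carbon comes anti to it and places isopropenyl cis to methyl.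

Step 3
Reactants: 7 (3R,4R)-4-ethenyl-4-methyl-3-(prop-1-en-2-yl)cyclohexan-1-one
Product: 8 (3R,4R)-4-ethenyl-4-methyl-3-(prop-1-en-2-yl)cyclohexane-1-carbonitrile (both C-1 epimers)
Conditions: TosMIC, KOtBu, EtOH (2 equiv), DME, 0 to 40 °C; aqueous work-up
Reagents that add atoms: p-toluenesulfonylmethyl isocyanide (TosMIC), Cc1ccc(cc1)S(=O)(=O)C[N+]#[C-]
Why: Van Leusen reductive cyanation turns the unhindered ring ketone into the one-carbon-longer nitrile; the configuration at the new CH is not yet fixed and is set in step 4.

Step 4
Reactants: 8 (3R,4R)-4-ethenyl-4-methyl-3-(prop-1-en-2-yl)cyclohexane-1-carbonitrile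
Product: 10 1-[(1S,3R,4R)-4-ethenyl-4-methyl-3-(prop-1-en-2-yl)cyclohexyl]ethan-1-one, via N-bromomagnesio ketimine 9 (not isolated)
Conditions: MeMgBr, CuBr (5 mol %), THF, reflux; 1 M aq. HCl, rt; then K2CO3 (cat.), MeOH, rt
Reagents that add atoms: methylmagnesium bromide, C[Mg]Br; water, O
Why: Grignard addition to the nitrile and hydrolysis of the metallo-imine give the methyl ketone; base equilibration of the α-centre should favour the equatorial acetyl, cis to the equatorial isopropenyl in the chair locked by the trans vinyl/isopropenyl pair, and any axial epimer is recycled through the same equilibration.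

Step 5
Reactants: 10 1-[(1S,3R,4R)-4-ethenyl-4-methyl-3-(prop-1-en-2-yl)cyclohexyl]ethan-1-one
Product: 12 1-[(1S,3R,4R)-4-ethenyl-4-methyl-3-(prop-1-en-2-yl)cyclohexyl]ethenyl trifluoromethanesulfonate, via lithium enolate 11 (not isolated)
Conditions: LiN(iPr)2 (LDA), THF, −78 °C; PhNTf2, −78 to 0 °C
Reagents that add atoms: N-phenylbis(trifluoromethanesulfonimide), O=S(=O)(N(c1ccccc1)S(=O)(=O)C(F)(F)F)C(F)(F)F
Why: Kinetic deprotonation of a methyl ketone occurs at the methyl group, not at the tertiary ring CH, so O-triflation gives the terminal enol triflate without touching the adjacent stereocentre.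

Step 6
Reactants: 12 1-[(1S,3R,4R)-4-ethenyl-4-methyl-3-(prop-1-en-2-yl)cyclohexyl]ethenyl trifluoromethanesulfonate
Product: 13 2-[(1S,3R,4R)-4-ethenyl-4-methyl-3-(prop-1-en-2-yl)cyclohexyl]prop-2-enal
Conditions: Pd(PPh3)4 (5 mol %), CO (1 atm), Bu3SnH (slow addition), LiCl, THF, 50 °C
Reagents that add atoms: carbon monoxide, [C-]#[O+]
Why: Palladium-catalysed reductive carbonylation (formylation) of an enol triflate: oxidative addition, CO insertion and hydride transfer from tin to the acyl-palladium give the 2-substituted acrolein; the isolated alkenes are inert.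

Step 7
Reactants: 13 2-[(1S,3R,4R)-4-ethenyl-4-methyl-3-(prop-1-en-2-yl)cyclohexyl]prop-2-enal; 14 alantolactone
Product: 15 target spiro-dihydropyran lactone (CNP0175206.1)
Conditions: 14 (2 equiv), BHT (cat.), toluene (concentrated), 110 °C, sealed tube
Reagents that add atoms: none
Why: Thermal hetero-Diels–Alder reaction of the 1-oxadiene of 13 with the exocyclic alkene of the α-methylene lactone, with acrolein-dimer regiochemistry (oxygen to the carbonyl-bearing carbon); approach on the convex face of the cis-fused lactone, the face of the two ring-fusion hydrogens, should set the spiro centre as in the target.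

**Compound list**

1 | (E)-2-methylbut-2-enal (tiglic aldehyde) | C/C=C(\C)C=O | starting material
2 | but-3-en-2-one (methyl vinyl ketone) | CC(=O)C=C | starting material
3 | (R)-2-ethenyl-2-methyl-5-oxohexanal (keto-aldehyde) | C=C[C@@](C=O)(C)CCC(C)=O | intermediate (not isolated)
4 | (4R)-4-ethenyl-3-hydroxy-4-methylcyclohexan-1-one (ketol, carbinol epimers) | C=C[C@@]1(C)CCC(=O)CC1O | intermediate (not isolated)
5 | (R)-4-ethenyl-4-methylcyclohex-2-en-1-one | C=C[C@@]1(C)CCC(=O)C=C1 | intermediate
6 | bromomagnesium enolate of 7 | C=C[C@@]1(C)CCC(O[Mg]Br)=C[C@@H]1C(=C)C | intermediate (not isolated)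
7 | (3R,4R)-4-ethenyl-4-methyl-3-(prop-1-en-2-yl)cyclohexan-1-one | C=C[C@@]1(C)CCC(=O)C[C@@H]1C(=C)C | intermediate
8 | (3R,4R)-4-ethenyl-4-methyl-3-(prop-1-en-2-yl)cyclohexane-1-carbonitrile (C-1 epimers) | C=C[C@@]1(C)CCC(C#N)C[C@@H]1C(=C)C | intermediate
9 | N-bromomagnesio ketimine from 8 | C=C[C@@]1(C)CCC(C(C)=N[Mg]Br)C[C@@H]1C(=C)C | intermediate (not isolated)
10 | 1-[(1S,3R,4R)-4-ethenyl-4-methyl-3-(prop-1-en-2-yl)cyclohexyl]ethan-1-one | C=C[C@@]1(C)CC[C@H](C(C)=O)C[C@@H]1C(=C)C | intermediate
11 | lithium enolate of 10 (methyl side) | C=C[C@@]1(C)CC[C@H](C(=C)O[Li])C[C@@H]1C(=C)C | intermediate (not isolated)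
12 | 1-[(1S,3R,4R)-4-ethenyl-4-methyl-3-(prop-1-en-2-yl)cyclohexyl]ethenyl trifluoromethanesulfonate | C=C[C@@]1(C)CC[C@H](C(=C)OS(=O)(=O)C(F)(F)F)C[C@@H]1C(=C)C | intermediate
13 | 2-[(1S,3R,4R)-4-ethenyl-4-methyl-3-(prop-1-en-2-yl)cyclohexyl]prop-2-enal | C=C[C@@]1(C)CC[C@H](C(=C)C=O)C[C@@H]1C(=C)C | intermediate
14 | alantolactone, (3aR,5S,8aR,9aR) | C=C1C(=O)O[C@@H]2C[C@@]3(C)CCC[C@H](C)C3=C[C@@H]21 | starting material
15 | target: spiro[dihydropyran–eudesmanolide] carrying the elemane cyclohexyl group on the enol-ether carbon | C=C[C@@]1(C)CC[C@H](C2=CO[C@@]3(CC2)C(=O)O[C@@H]2C[C@@]4(C)CCC[C@H](C)C4=C[C@@H]23)C[C@@H]1C(=C)C | target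

**Count**

Total steps: 7. Longest linear sequence: 7 steps (1 and 2 to 15); alantolactone joins in the last step.

**Steps most likely to fail, with fallbacks**

1. Step 1 (proposed new method). What may go wrong: γ-alkylation or [4+2] addition of the dienamine instead of α-attack, or loss of control over dienamine geometry, leading to poor site selectivity or low enantioselectivity. Fallback (known chemistry), setting out from 1 and 2 and coming back at 7: the pyrrolidine dienamine of 1 is annulated with 2 in the racemic Stork manner (pyrrolidine, toluene, reflux; 2; then AcOH/NaOAc/H2O, reflux) to racemic 4-ethenyl-4-methylcyclohex-2-en-1-one F1. Dehydrogenation with 2-iodoxybenzoic acid (DMSO, 70 °C) gives the achiral 4-ethenyl-4-methylcyclohexa-2,5-dien-1-one F2. A rhodium-catalysed enantioselective 1,4-addition of isopropenylboronic acid pinacol ester (Rh(acac)(C2H4)2, BINAP of the appropriate sense, dioxane/H2O, 90 °C) then desymmetrises F2 to (4S,5R)-4-ethenyl-4-methyl-5-(prop-1-en-2-yl)cyclohex-2-en-1-one F3; the ligand selects between the two enantiotopic enone termini and the substrate bias (attack anti to vinyl) fixes the face. Conjugate reduction of the remaining enone with [(Ph3P)CuH]6 in toluene gives 7.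

2. Step 2. What may go wrong: poor facial selectivity at the β-carbon, since methyl and vinyl differ little in size, or competing 1,2-addition. Fallback, setting out from 5 and coming back at 7: substrate control is replaced by ligand control, using a rhodium-catalysed 1,4-addition of isopropenylboronic acid pinacol ester (Rh(acac)(C2H4)2, BINAP, dioxane/H2O) with the ligand enantiomer whose intrinsic face preference is the methyl face of 5 (matched double stereodifferentiation). This makes no new compound (F0).

3. Step 7. What may go wrong: a slow cycloaddition between two electron-poor partners is outrun by self-dimerisation or polymerisation of the enal, or the partners degrade thermally. Fallback, setting out from 10 (as its lithium enolate 11) and 14 and coming back at 15, builds the dihydropyran stepwise. Enolate 11 (LDA, THF, −78 °C) adds in Michael fashion to the exocyclic methylene of 14; the resulting lactone enolate is oxidised in the same flask with 3-phenyl-2-(phenylsulfonyl)oxaziridine on the convex face, and the tertiary alkoxide is silylated (Me3SiCl) to give the keto silyl ether F4. A Wittig reaction with (methoxymethylene)triphenylphosphorane gives the methyl enol ether F5. Pyridinium p-toluenesulfonate in warm toluene then removes the silyl group, closes the six-membered mixed acetal F6 (not isolated) by attack of the tertiary hydroxyl on the protonated enol ether, and eliminates methanol to give 15.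

Further compounds
F1 | step 1 | racemic 4-ethenyl-4-methylcyclohex-2-en-1-one | C=CC1(C)CCC(=O)C=C1
F2 | step 1 | 4-ethenyl-4-methylcyclohexa-2,5-dien-1-one | C=CC1(C)C=CC(=O)C=C1
F3 | step 1 | (4S,5R)-4-ethenyl-4-methyl-5-(prop-1-en-2-yl)cyclohex-2-en-1-one | C=C[C@@]1(C)C=CC(=O)C[C@@H]1C(=C)C
F0 | step 2 | none | none
F4 | step 7 | 11-(trimethylsilyloxy)-11,13-dihydroalantolactone carrying at C-13 the CH2C(=O)-[(1S,3R,4R)-4-ethenyl-4-methyl-3-(prop-1-en-2-yl)cyclohexyl] group (silyloxy on the convex face) | C=C[C@@]1(C)CC[C@H](C(=O)CC[C@]2(O[Si](C)(C)C)C(=O)O[C@@H]3C[C@@]4(C)CCC[C@H](C)C4=C[C@H]23)C[C@@H]1C(=C)C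
F5 | step 7 | methyl enol ether (E/Z) from methoxymethylenation of the ketone of F4 | C=C[C@@]1(C)CC[C@H](C(=COC)CC[C@]2(O[Si](C)(C)C)C(=O)O[C@@H]3C[C@@]4(C)CCC[C@H](C)C4=C[C@H]23)C[C@@H]1C(=C)C
F6 | step 7 | spiro 2-methoxytetrahydropyran mixed acetal (epimers at the two new ring carbons) | C=C[C@@]1(C)CC[C@H](C2C(OC)O[C@@]3(CC2)C(=O)O[C@@H]2C[C@@]4(C)CCC[C@H](C)C4=C[C@@H]23)C[C@@H]1C(=C)C
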